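**Plan**

Numbering: C1 is the carbinol carbon on ring G (4-hydroxy-3-methoxyphenyl), C2 the methine on ring S (4-hydroxy-3,5-dimethoxyphenyl), C3 the CH2OH; the target is (1S,2S).
Retrosynthesis: the C1–O bond is cut first. C1 lies para to the free phenol of ring G, so its OH is formally water added to the exocyclic carbon of the ring-G p-quinone methide. The C1–C2 bond is cut next, to a ring-G benzyl bromide and a ring-S arylacetyl unit whose carboxyl carbon becomes C3.
Forward: the chain is joined by alkylating the ring-S arylacetyl oxazolidinone with the ring-G benzyl bromide (C1–C2). The auxiliary is reduced off to the C3 alcohol and ring G is debenzylated. The only ring made, a 1,3,2-dioxaborinane (C1, C2, C3, O, B, O), closes when a phenylboronic hemiester on the C3 oxygen delivers its B–OH to C1 of the DDQ-generated quinone methide. Boron and the ring-S pivalate are then removed.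
Stereochemistry: C2 comes from (S)-4-benzyl-2-oxazolidinone (Evans alkylation). C1 is set from C2 in the ring closure, which should give the trans-4,5-diaryl dioxaborinane and hence the (1S,2S)-diol.

Key step: step 7

Assumption: 1, 3, 6 and 12 are taken as commercial; the ring-S phenol is carried as its pivalate (no α-hydrogen, inert to base and DDQ) so that ring G holds the only free phenol at the ring closure.

**Route**

Step 1
Reactants: 1 (4-hydroxy-3,5-dimethoxyphenyl)acetic acid
Product: 2 [3,5-dimethoxy-4-(pivaloyloxy)phenyl]acetic acid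
Conditions: PivCl (2 equiv), 2 M aq NaOH, THF, 0 °C; then 1 M HCl to pH 2
Reagents that add atoms: pivaloyl chloride, CC(C)(C)C(=O)Cl
Why: Schotten–Baumann O-acylation; in aqueous alkali only the phenoxide keeps the pivaloyl group, because any carboxylic–pivalic mixed anhydride is hydrolysed back to the carboxylate.

Step 2
Reactants: 2 [3,5-dimethoxy-4-(pivaloyloxy)phenyl]acetic acid; 3 (S)-4-benzyl-2-oxazolidinone
Product: 5 (S)-4-benzyl-3-[2-(3,5-dimethoxy-4-pivaloyloxyphenyl)acetyl]oxazolidin-2-one, via mixed pivalic anhydride 4 (not isolated)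
Conditions: PivCl (1.05 equiv), Et3N (2.5 equiv), THF, −20 °C; then 3, LiCl (1.1 equiv), −20 °C → rt
Reagents that add atoms: none
Why: N-acylation of the oxazolidinone through a mixed pivalic anhydride with LiCl/Et3N activation; attack should occur at the unhindered arylacetyl carbonyl, and the aryl pivalate is inert.

Step 3
Reactants: 6 (4-benzyloxy-3-methoxyphenyl)methanol (O-benzylvanillyl alcohol)
Product: 7 O-benzylvanillyl bromide (4-benzyloxy-3-methoxybenzyl bromide)
Conditions: PBr3 (0.4 equiv), Et2O, 0 °C; used at once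
Reagents that add atoms: phosphorus tribromide, BrP(Br)Br
Why: bromination of a benzylic alcohol with PBr3 by displacement of its phosphite ester; the electron-rich bromide is labile and is therefore not stored or chromatographed.

Step 4
Reactants: 5 (S)-4-benzyl-3-[2-(3,5-dimethoxy-4-pivaloyloxyphenyl)acetyl]oxazolidin-2-one; 7 O-benzylvanillyl bromide
Product: 9 (S)-4-benzyl-3-[(S)-3-(4-benzyloxy-3-methoxyphenyl)-2-(3,5-dimethoxy-4-pivaloyloxyphenyl)propanoyl]oxazolidin-2-one, via sodium Z-enolate 8 (not isolated)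
Conditions: NaN(SiMe3)2 (1.05 equiv), THF, −78 °C; then 7 (1.3 equiv), −78 → −30 °C
Reagents that add atoms: none
Why: Evans asymmetric alkylation; the sodium-chelated Z-enolate 8 should be attacked by the benzylic bromide on the face opposite the C4 benzyl group of the auxiliary, which sets C2 as S, and the pivalate is too hindered to react at −78 °C.

Step 5
Reactants: 9 (S)-4-benzyl-3-[(S)-3-(4-benzyloxy-3-methoxyphenyl)-2-(3,5-dimethoxy-4-pivaloyloxyphenyl)propanoyl]oxazolidin-2-one
Product: 10 (S)-3-(4-benzyloxy-3-methoxyphenyl)-2-(3,5-dimethoxy-4-pivaloyloxyphenyl)propan-1-ol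
Conditions: NaBH4 (3 equiv), THF/H2O (4:1), 0 °C → rt
Reagents that add atoms: none
Why: reductive cleavage of an N-acyloxazolidinone with borohydride; hydride attacks the activated exocyclic imide carbonyl and reduces the released aldehyde to the primary alcohol, while the hindered aryl pivalate should survive and C2 is not deprotonated.

Step 6
Reactants: 10 (S)-3-(4-benzyloxy-3-methoxyphenyl)-2-(3,5-dimethoxy-4-pivaloyloxyphenyl)propan-1-ol
Product: 11 (S)-3-(4-hydroxy-3-methoxyphenyl)-2-(3,5-dimethoxy-4-pivaloyloxyphenyl)propan-1-ol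
Conditions: H2 (1 atm), 10% Pd/C, EtOAc, rt
Reagents that add atoms: none
Why: hydrogenolysis of a benzyl aryl ether over Pd/C frees the ring-G phenol; pivalate, primary alcohol and the C2 centre are inert under these neutral conditions.

Step 7
Reactants: 11 (S)-3-(4-hydroxy-3-methoxyphenyl)-2-(3,5-dimethoxy-4-pivaloyloxyphenyl)propan-1-ol; 12 phenylboronic acid
Product: 15 (4S,5S)-4-(4-hydroxy-3-methoxyphenyl)-5-(3,5-dimethoxy-4-pivaloyloxyphenyl)-2-phenyl-1,3,2-dioxaborinane, via boronic hemiester 13 (not isolated), via quinone methide 14 (not isolated)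
Conditions: 12 (1.5 equiv), 4 Å MS, CH2Cl2 (0.02 M), rt, 1 h; then DDQ (1.05 equiv), 0 °C → rt
Reagents that add atoms: none
Why: Proposed new method: the C3 alcohol of 11 and 12 condense to hemiester 13, DDQ dehydrogenates the only free phenol (hydride from benzylic C1, proton from the ring-G OH) to the p-quinone methide 14, and the boron-bound OH then adds to the exocyclic carbon C1 in an oxa-1,6-addition that re-aromatises ring G, with the hydroquinone DDQH2 acting as proton shuttle. The closest known reactions are the DDQ-mediated oxidative cyclisation of 4-(hydroxyalkyl)phenols to cyclic benzylic ethers through p-quinone methides and the intramolecular oxa-Michael addition of boronic acid hemiesters to enones; addition of a B–OH to a quinone methide in this manner is without precedent. The 1,3,2-dioxaborinane (C1, C2, C3, O, B, O) closes in a 6-exo-trig mode, whereas the free C3–OH could only close an oxetane, so the two-atom B–O extension is what allows internal delivery of oxygen. The new C1 centre is controlled by C2: allylic 1,3-strain holds C2–H in the plane of the quinone methide, the CH2OB arm attacks from its own face through a chair with both aryl groups equatorial to give the trans-(4S,5S) ring, and because the p-hydroxybenzylic C–O bond can re-ionise to 14 any cis isomer should drain to the more stable trans one. The step needs chemoselective oxidation of ring G and diastereoselection at C1; the first is secured by the ring-S phenol being an aryl pivalate that cannot form a quinone methide and by using only 1.05 equiv of DDQ, the second by the C2 stereocentre as described.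

Step 8
Reactants: 15 (4S,5S)-4-(4-hydroxy-3-methoxyphenyl)-5-(3,5-dimethoxy-4-pivaloyloxyphenyl)-2-phenyl-1,3,2-dioxaborinane
Product: 16 (1S,2S)-1-(4-hydroxy-3-methoxyphenyl)-2-(3,5-dimethoxy-4-pivaloyloxyphenyl)propane-1,3-diol
Conditions: HN(CH2CH2OH)2 (1.2 equiv), THF/Et2O, rt; filtration
Reagents that add atoms: none
Why: transesterification of a boronic ester with diethanolamine; the N→B chelated bicyclic phenylboronate is strongly favoured and should precipitate, releasing the 1,3-diol without acid or oxidant, so the p-hydroxybenzylic C1–O bond and its configuration are not touched.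

Step 9
Reactants: 16 (1S,2S)-1-(4-hydroxy-3-methoxyphenyl)-2-(3,5-dimethoxy-4-pivaloyloxyphenyl)propane-1,3-diol
Product: 17 (1S,2S)-1-(4-hydroxy-3-methoxyphenyl)-2-(4-hydroxy-3,5-dimethoxyphenyl)propane-1,3-diol
Conditions: K2CO3 (0.2 equiv), degassed MeOH, rt → 40 °C, Ar
Reagents that add atoms: none
Why: base-catalysed methanolysis (transesterification) of an aryl pivalate; the phenoxide is a good leaving group, and under mild carbonate the p-hydroxybenzylic alcohol should not ionise, so neither stereocentre is at risk.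

**Compound list**

1 | (4-hydroxy-3,5-dimethoxyphenyl)acetic acid | COc1cc(CC(=O)O)cc(OC)c1O | starting material
2 | [3,5-dimethoxy-4-(pivaloyloxy)phenyl]acetic acid | COc1cc(CC(=O)O)cc(OC)c1OC(=O)C(C)(C)C | intermediate
3 | (S)-4-benzyl-2-oxazolidinone | O=C1N[C@@H](Cc2ccccc2)CO1 | starting material
4 | [3,5-dimethoxy-4-(pivaloyloxy)phenyl]acetic pivalic anhydride | COc1cc(CC(=O)OC(=O)C(C)(C)C)cc(OC)c1OC(=O)C(C)(C)C | intermediate
5 | (S)-4-benzyl-3-[2-(3,5-dimethoxy-4-pivaloyloxyphenyl)acetyl]oxazolidin-2-one | COc1cc(CC(=O)N2C(=O)OC[C@@H]2Cc3ccccc3)cc(OC)c1OC(=O)C(C)(C)C | intermediate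
6 | (4-benzyloxy-3-methoxyphenyl)methanol | COc1cc(CO)ccc1OCc2ccccc2 | starting material
7 | 4-benzyloxy-3-methoxybenzyl bromide | COc1cc(CBr)ccc1OCc2ccccc2 | intermediate
8 | sodium (Z)-enolate of 5 | COc1cc(/C=C(\[O-])N2C(=O)OC[C@@H]2Cc3ccccc3)cc(OC)c1OC(=O)C(C)(C)C.[Na+] | intermediate
9 | (S)-4-benzyl-3-[(S)-3-(4-benzyloxy-3-methoxyphenyl)-2-(3,5-dimethoxy-4-pivaloyloxyphenyl)propanoyl]oxazolidin-2-one | COc1cc(C[C@H](C(=O)N2C(=O)OC[C@@H]2Cc3ccccc3)c4cc(OC)c(OC(=O)C(C)(C)C)c(OC)c4)ccc1OCc5ccccc5 | intermediate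
10 | (S)-3-(4-benzyloxy-3-methoxyphenyl)-2-(3,5-dimethoxy-4-pivaloyloxyphenyl)propan-1-ol | COc1cc(C[C@H](CO)c2cc(OC)c(OC(=O)C(C)(C)C)c(OC)c2)ccc1OCc3ccccc3 | intermediate
11 | (S)-3-(4-hydroxy-3-methoxyphenyl)-2-(3,5-dimethoxy-4-pivaloyloxyphenyl)propan-1-ol | COc1cc(C[C@H](CO)c2cc(OC)c(OC(=O)C(C)(C)C)c(OC)c2)ccc1O | intermediate
12 | phenylboronic acid | OB(O)c1ccccc1 | starting material
13 | (S)-3-(4-hydroxy-3-methoxyphenyl)-2-(3,5-dimethoxy-4-pivaloyloxyphenyl)propyl hydrogen phenylboronate | COc1cc(C[C@H](COB(O)c2ccccc2)c3cc(OC)c(OC(=O)C(C)(C)C)c(OC)c3)ccc1O | intermediate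
14 | (S)-2-(3,5-dimethoxy-4-pivaloyloxyphenyl)-3-(3-methoxy-4-oxocyclohexa-2,5-dien-1-ylidene)propyl hydrogen phenylboronate | COC1=CC(=C[C@H](COB(O)c2ccccc2)c3cc(OC)c(OC(=O)C(C)(C)C)c(OC)c3)C=CC1=O | intermediate
15 | (4S,5S)-4-(4-hydroxy-3-methoxyphenyl)-5-(3,5-dimethoxy-4-pivaloyloxyphenyl)-2-phenyl-1,3,2-dioxaborinane (trans) | COc1cc([C@H]2OB(c3ccccc3)OC[C@@H]2c4cc(OC)c(OC(=O)C(C)(C)C)c(OC)c4)ccc1O | intermediate
16 | (1S,2S)-1-(4-hydroxy-3-methoxyphenyl)-2-(3,5-dimethoxy-4-pivaloyloxyphenyl)propane-1,3-diol | COc1cc([C@@H](O)[C@H](CO)c2cc(OC)c(OC(=O)C(C)(C)C)c(OC)c2)ccc1O | intermediate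
17 | (1S,2S)-1-(4-hydroxy-3-methoxyphenyl)-2-(4-hydroxy-3,5-dimethoxyphenyl)propane-1,3-diol | COc1cc([C@@H](O)[C@H](CO)c2cc(OC)c(O)c(OC)c2)ccc1O | target

**Step count and risks**

Total steps: 9. Longest linear sequence: 8 (steps 1, 2, 4, 5, 6, 7, 8, 9 from compound 1); step 3 is a one-step side branch.

Steps most likely to fail:

Step 7. The quinone methide may tautomerise to the conjugated stilbene, be captured intermolecularly, or be attacked with insufficient facial discrimination. Both stereocentres would then be set by a known auxiliary-controlled anti-aldol addition that sets out from imide 5. MgCl2 (cat.), Et3N and Me3SiCl in EtOAc with 4-benzyloxy-3-methoxybenzaldehyde should react through the magnesium-chelated Z-enolate, on the same enolate face as the alkylation of step 4. This should give the silylated anti adduct (S)-4-benzyl-3-[(2R,3S)-3-(4-benzyloxy-3-methoxyphenyl)-2-(3,5-dimethoxy-4-pivaloyloxyphenyl)-3-(trimethylsilyloxy)propanoyl]oxazolidin-2-one F1. Dilute HCl in THF would free the aldol (S)-4-benzyl-3-[(2R,3S)-3-(4-benzyloxy-3-methoxyphenyl)-3-hydroxy-2-(3,5-dimethoxy-4-pivaloyloxyphenyl)propanoyl]oxazolidin-2-one F2. NaBH4 in wet THF would give (1S,2S)-1-(4-benzyloxy-3-methoxyphenyl)-2-(3,5-dimethoxy-4-pivaloyloxyphenyl)propane-1,3-diol F3. Hydrogenolysis over Pd/C in EtOAc then returns to the route at diol 16, before step 9.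

Step 4. Alkylation of the stabilised enolate may stall, the electron-rich bromide may be lost by ionisation, or C2 may epimerise under base. The C1–C2 bond would then be made as an alkene and C2 set by catalytic asymmetric hydrogenation, setting out from acid 2. Perkin condensation with 4-benzyloxy-3-methoxybenzaldehyde (Ac2O, Et3N, 110 °C) should give (E)-3-(4-benzyloxy-3-methoxyphenyl)-2-(3,5-dimethoxy-4-pivaloyloxyphenyl)acrylic acid F4. Hydrogenation with Ru(OAc)2(BINAP) in MeOH, the ligand enantiomer being chosen in a test run to give the S acid, should give (S)-3-(4-benzyloxy-3-methoxyphenyl)-2-(3,5-dimethoxy-4-pivaloyloxyphenyl)propanoic acid F5. BH3·THF, which reduces the acid but not the aryl pivalate, then returns to the route at alcohol 10.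

Step 5. The pivalate protecting group may be lost during hydride reduction. It would then be given up on purpose, setting out from imide 9. Excess LiBH4 in THF/MeOH at rt should cleave auxiliary and pivalate together to give (S)-3-(4-benzyloxy-3-methoxyphenyl)-2-(4-hydroxy-3,5-dimethoxyphenyl)propan-1-ol F6. Phenoxide-selective acylation under phase transfer (pivaloyl chloride, aq NaOH/CH2Cl2, Bu4NHSO4) should put the pivalate back on the phenol only and return to the route at alcohol 10.

**Further compounds**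

F1 | step 7 | (S)-4-benzyl-3-[(2R,3S)-3-(4-benzyloxy-3-methoxyphenyl)-2-(3,5-dimethoxy-4-pivaloyloxyphenyl)-3-(trimethylsilyloxy)propanoyl]oxazolidin-2-one | COc1cc([C@@H](O[Si](C)(C)C)[C@H](C(=O)N2C(=O)OC[C@@H]2Cc3ccccc3)c4cc(OC)c(OC(=O)C(C)(C)C)c(OC)c4)ccc1OCc5ccccc5
F2 | step 7 | (S)-4-benzyl-3-[(2R,3S)-3-(4-benzyloxy-3-methoxyphenyl)-3-hydroxy-2-(3,5-dimethoxy-4-pivaloyloxyphenyl)propanoyl]oxazolidin-2-one | COc1cc([C@@H](O)[C@H](C(=O)N2C(=O)OC[C@@H]2Cc3ccccc3)c4cc(OC)c(OC(=O)C(C)(C)C)c(OC)c4)ccc1OCc5ccccc5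
F3 | step 7 | (1S,2S)-1-(4-benzyloxy-3-methoxyphenyl)-2-(3,5-dimethoxy-4-pivaloyloxyphenyl)propane-1,3-diol | COc1cc([C@@H](O)[C@H](CO)c2cc(OC)c(OC(=O)C(C)(C)C)c(OC)c2)ccc1OCc3ccccc3
F4 | step 4 | (E)-3-(4-benzyloxy-3-methoxyphenyl)-2-(3,5-dimethoxy-4-pivaloyloxyphenyl)acrylic acid | COc1cc(/C=C(/C(=O)O)c2cc(OC)c(OC(=O)C(C)(C)C)c(OC)c2)ccc1OCc3ccccc3
F5 | step 4 | (S)-3-(4-benzyloxy-3-methoxyphenyl)-2-(3,5-dimethoxy-4-pivaloyloxyphenyl)propanoic acid | COc1cc(C[C@H](C(=O)O)c2cc(OC)c(OC(=O)C(C)(C)C)c(OC)c2)ccc1OCc3ccccc3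
F6 | step 5 | (S)-3-(4-benzyloxy-3-methoxyphenyl)-2-(4-hydroxy-3,5-dimethoxyphenyl)propan-1-ol | COc1cc(C[C@H](CO)c2cc(OC)c(O)c(OC)c2)ccc1OCc3ccccc3
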